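## The problem

Trachelogenin (17) is a dibenzylbutyrolactone. Its γ-lactone (O1, C2=O, C3, C4, C5) carries a hydroxyl and a 4-hydroxy-3-methoxybenzyl group on C3 and a 3,4-dimethoxybenzyl group on C4. Both centres are S, the two benzyl groups are trans, and the hydroxyl is cis to the C4 benzyl group. The difficulty sits in the C3–C4 bond: C3 is a fully substituted carbinol carbon next to the lactone carbonyl, and neither C3 nor C4 has an acidic hydrogen in 17, so a wrong configuration cannot be repaired by late equilibration. C4 is the easier centre and could steer C3, but an electrophilic oxygen delivered to a C3 enolate would enter anti to the C4 benzyl group and give the wrong epimer. The C3–O bond is therefore better in place before, or formed together with, the C3–C bonds. The two aryl rings differ only in OH versus OMe at one position, so they must come from separate fragments, and the phenol must be masked against bases, oxidants and electrophilic metal carbenes. Both rings are electron-rich, which limits the oxidants, and any intermediate with a carbonyl β to the tertiary hydroxyl (a C5 aldehyde) is open to retro-aldol cleavage and to epimerisation at C4. The enabling feature is that C3 holds both the hydroxyl oxygen and the bond to C4. Formally C3 is a carbene carbon inserted between the oxygen and the γ-carbon of an allylic alcohol, with C2 arriving as the ester of the carbene precursor and C5 as the alkene carbon left by the allylic transposition.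

## Retrosynthesis

**17 from 16.** Only the phenolic O–benzyl bond is cut. A benzyl ether is chosen over a silyl ether or acetate because it survives Grignard-free base, hydride, the metal carbenoid and the oxidative cleavage. It leaves under neutral hydrogenolysis at a stage where no alkene remains. The forward step must leave the lactone and the homobenzylic tertiary alcohol alone.

**16 from 14, and 14 from 12.** The acyl–O1 bond of the lactone is cut to the γ-hydroxy ester 15, the C5 alcohol is traced to aldehyde 14, and the aldehyde to the E-propenyl group of 12. Keeping the ring intact through the carbenoid step would put the diazo group on a lactone with a tertiary β-hydrogen at C4 (see Alternative 3). The acyclic ester 12 avoids this, at the price of two carbons lost as acetaldehyde. The forward steps must cleave one alkene beside two electron-rich arenes and reduce the aldehyde before C4 can epimerise.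

**12 from 5 and 10 (key cut).** The C3–O and C3–C4 bonds (lactone numbering; C2–O and C2–C3 of hexenoate 12) are cut together. C3 becomes the carbene carbon of diazo ester 5 and the oxygen and C4 come from allylic alcohol 10. Against an aldol or enolate alkylation at C3, this cut forms the quaternary centre intramolecularly within an ylide, not by a hindered intermolecular substitution. It also brings the oxygen in with the correct sense relative to C4. Both precursors are small, of equal size and carry at most one stereocentre. The forward reaction must favour ylide formation and [2,3]-shift over 1,2-hydride shift and O–H insertion, transfer the carbinol chirality to C4, and let the catalyst set C3.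

**10 from 9, and 9 from 6 and 7.** The E-alkene is traced to the alkyne of 9, and the propargylic CH2–C(sp) bond is cut to (R)-but-3-yn-2-ol 6 and 3,4-dimethoxybenzyl bromide 7. An alkyne route guarantees a single alkene geometry, which a cross-metathesis would not. The geometry matters because the Z-alcohol would deliver the other C4 configuration. The carbinol centre is bought, not made.

**5 from 4, 4 from 3, and 3 from 1 and 2.** The diazo group is traced to the acetyl group of β-keto ester 4 (deacylative diazo transfer). The benzylic C–C bond is traced through alkylidene 3 to O-benzylvanillin 1 and methyl acetoacetate 2. This uses the stable aldehyde in place of the labile electron-rich benzyl halide. The forward sequence must reduce the C=C bond without touching the benzyl ether.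

## Roads not taken

**Alternative 1:** The C4–C(benzylic) and C3–CH2Ar bonds are cut on a preformed ring. Lithiated 2-(3,4-dimethoxyphenyl)-1,3-dithiane A3 would add to C4 of the chiral butenolide (5R)-3-(benzyloxy)-5-(l-menthyloxy)furan-2(5H)-one A2, anti to the acetal. The α-benzyloxy enolate would then be trapped with 4-(benzyloxy)-3-methoxybenzyl bromide A4 anti to the dithianyl group, giving lactone A1.
- Merits: tandem addition–alkylation on menthyloxybutenolides is among the best-tested entries to trans-dibenzylbutyrolactones. Both centres follow from steric approach control, and the sense (benzyl trans, oxygen cis to the C4 substituent) is the one 17 needs.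
- Weak points: A2 is an enol ether of an α-keto lactone. It is not an article of commerce and is a poorer acceptor than the parent butenolide. The second bond requires intermolecular alkylation of a tetrasubstituted α-alkoxy enolate next to a 2-aryl-dithianyl group, where proton return or O-alkylation can win. After A1 the route still needs desulfurisation, reductive removal of the acetal with relactonisation, and debenzylation. It also consumes a stoichiometric auxiliary and a sulfur reagent.
- Comparison: its stereochemical model is better precedented than the catalyst control at C3 in the chosen plan. The chosen plan sets against this a catalytic, auxiliary-free step that forms the quaternary centre inside an ylide, with both partners made in two or three steps from purchasable materials.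

**Alternative 2:** The C4–C5 bond and the benzylic CH2–aryl bond are cut. The ate complex of vinylboronate A6 and (benzyloxymethyl)lithium A7 would couple with 3,4-dimethoxyphenyl triflate A8 under Pd(OAc)2 and a chiral bisphosphine. The oxymethyl group migrates to the internal carbon as the aryl group bonds to the terminal one, giving secondary boronate A5.
- Merits: a catalytic enantioselective three-component assembly of C4 with C5 already at the alcohol oxidation level, so no carbons are thrown away later. In that respect it is better than the chosen plan.
- Weak points: A7 requires tin–lithium exchange and its migration is not the standard case of the reaction. More seriously, A5 solves only C4. The tetrasubstituted carbinol C3 would still have to be built from a secondary C–B bond with control relative to C4, over several further steps and with no obvious stereospecific method.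
- Comparison: the chosen plan forms both centres and both bonds to C3 in one step, and obtains C4 from a purchased carbinol centre, not from an asymmetric catalyst.

**Alternative 3:** The C3–O and C3–CH2Ar bonds are cut on the intact lactone. The carbenoid from diazo lactone (R)-A10 (with Cu(hfacac)2 or Rh2(OAc)4) would be captured by the dibenzylic ether A11, and the oxonium ylide would undergo a [1,2]-benzyl shift to A9.
- Merits: this is the closest relative of the chosen plan. It is shorter after the key step, because one hydrogenolysis would remove both benzylic groups of A9.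
- Weak points: intermolecular ylide formation from a dialkyl ether is slow next to attack on the electron-rich arenes. The [1,2]-shift runs through a radical pair, with lower efficiency and weaker stereocontrol than a concerted shift. A10 carries a tertiary β-hydrogen on the C4 stereocentre, so a 1,2-hydride shift to the butenolide would erase the only stereocentre present. Half of A11 is wasted.
- Comparison: the chosen plan pays two extra steps (alkene cleavage, reduction) for a symmetry-allowed [2,3]-shift with predictable chirality transfer, and for a diazo precursor whose hydride shift destroys no stereocentre.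

Key step: step 6

Assumption: the sense of induction of a chiral dirhodium carboxylate at the carbinol carbon is not established for an α-benzyl carbenoid. The route is written with Rh2(S-PTTL)4 (dirhodium tetrakis[N-phthaloyl-(S)-tert-leucinate]); its enantiomer would replace it unchanged if the opposite sense were found.

## Route

Step 1
Reactants: 1 4-(benzyloxy)-3-methoxybenzaldehyde; 2 methyl acetoacetate
Product: 3 methyl 2-[4-(benzyloxy)-3-methoxybenzylidene]-3-oxobutanoate (E/Z mixture)
Conditions: piperidine (10 mol %), AcOH (10 mol %), toluene, reflux, Dean–Stark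
Reagents that add atoms: none
Why: Knoevenagel condensation of a non-enolisable aryl aldehyde with a β-keto ester, driven by azeotropic removal of water; the alkene geometry is irrelevant because the double bond is reduced next.

Step 2
Reactants: 3 methyl 2-[4-(benzyloxy)-3-methoxybenzylidene]-3-oxobutanoate
Product: 4 methyl 2-[4-(benzyloxy)-3-methoxybenzyl]-3-oxobutanoate (racemic)
Conditions: Hantzsch ester (diethyl 2,6-dimethyl-1,4-dihydropyridine-3,5-dicarboxylate, 1.2 equiv), EtOH, 70 °C
Reagents that add atoms: none
Why: Conjugate transfer hydrogenation of a doubly activated alkylidene by the dihydropyridine leaves ketone, ester and the benzyl ether untouched, which H2 over palladium would not; the new centre is racemic and is erased in step 3.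

Step 3
Reactants: 4 methyl 2-[4-(benzyloxy)-3-methoxybenzyl]-3-oxobutanoate
Product: 5 methyl 3-[4-(benzyloxy)-3-methoxyphenyl]-2-diazopropanoate
Conditions: p-ABSA (1.3 equiv), DBU (1.5 equiv), MeCN, 0 °C → rt
Reagents that add atoms: 4-acetamidobenzenesulfonyl azide (p-ABSA), CC(=O)Nc1ccc(cc1)S(=O)(=O)N=[N+]=[N-]
Why: Regitz deacylative diazo transfer: the enolate adds to the sulfonyl azide and the adduct fragments with loss of the acetyl group as the N-acylsulfonamide, the ketone being a better acyl donor than the ester.

Step 4
Reactants: 6 (R)-but-3-yn-2-ol; 7 3,4-dimethoxybenzyl bromide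
Product: 9 (R)-5-(3,4-dimethoxyphenyl)pent-3-yn-2-ol, via dimagnesium alkynide 8 (not isolated)
Conditions: EtMgBr (2.1 equiv), THF, 0 °C → rt; CuBr·SMe2 (10 mol %), then 7, 0 → 45 °C; aq. NH4Cl
Reagents that add atoms: none
Why: Double deprotonation gives the alkoxide/alkynyl Grignard, and monovalent copper catalyses C-benzylation of the alkynyl carbon by the reactive benzylic bromide while the magnesium alkoxide is too poor a nucleophile to be O-alkylated; no strong base remains to isomerise the 1-aryl-2-alkyne, and the carbinol centre is not touched.

Step 5
Reactants: 9 (R)-5-(3,4-dimethoxyphenyl)pent-3-yn-2-ol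
Product: 10 (R,E)-5-(3,4-dimethoxyphenyl)pent-3-en-2-ol
Conditions: LiAlH4 (1.5 equiv), THF, 0 → 45 °C; H2O, aq. NaOH work-up
Reagents that add atoms: none
Why: Alkoxide-directed trans-hydroalumination of a propargylic alcohol followed by protonolysis gives the E-allylic alcohol only; the carbinol centre is retained.

Step 6
Reactants: 5 methyl 3-[4-(benzyloxy)-3-methoxyphenyl]-2-diazopropanoate; 10 (R,E)-5-(3,4-dimethoxyphenyl)pent-3-en-2-ol
Product: 12 methyl (2S,3S,E)-2-[4-(benzyloxy)-3-methoxybenzyl]-3-(3,4-dimethoxybenzyl)-2-hydroxyhex-4-enoate, via oxonium ylide 11 (not isolated)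
Conditions: 10 (1.5 equiv), Rh2(S-PTTL)4 (1 mol %), toluene, −78 °C; 5 in toluene added over 3 h by syringe pump; −78 → −40 °C
Reagents that add atoms: none
Why: Proposed new method: the closest known reaction type is the dirhodium tetracarboxylate-catalysed tandem oxonium ylide formation/[2,3]-sigmatropic rearrangement of aryl- and vinyldiazoacetates with chiral secondary allylic alcohols, extended here to an α-benzyl diazoester, a class whose intermolecular carbenoid reactions under Rh2(S-PTTL)4 at −78 °C are known to outrun the 1,2-hydride shift; the reasoning is that an acceptor-only carbenoid is more, not less, electrophilic toward the hydroxyl oxygen and that its ylide needs only the same five-centre reorganisation. The catalyst expels N2 from 5, the hydroxyl oxygen of 10 adds to the carbene carbon to give ylide 11, and 11 rearranges through an envelope made of the carbanionic carbon, the oxygen, the carbinol carbon and the two alkene carbons, the O–H proton staying on oxygen hydrogen-bonded to the ester carbonyl, so that the allylic C–O bond breaks as C2–C3 forms. No ring closes. C3 of 12 is set by suprafacial chirality transfer from the (R)-carbinol centre: with the carbinol methyl pseudo-equatorial (allylic 1,3-strain minimised) the new bond forms on the alkene face that the oxygen leaves, which gives 3S and the E-propenyl group. C2 is set by the face of the ylide carbon left open by the chiral carboxylate ligands, which in the aryl and vinyl precedent override the alcohol at this centre; 2S is the configuration needed. The step needs chemoselectivity for ylide formation and shift over 1,2-hydride shift to the cinnamate and over 1,2-proton shift (O–H insertion); the bulky phthalimido ligands, −78 °C, excess 10 with slow addition of 5, an aprotic non-polar medium and the hindered secondary E-disubstituted alcohol are the means. The phenol is benzylated because a free phenol would capture the carbenoid itself.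

Step 7
Reactants: 12 methyl (2S,3S,E)-2-[4-(benzyloxy)-3-methoxybenzyl]-3-(3,4-dimethoxybenzyl)-2-hydroxyhex-4-enoate
Product: 14 methyl (2S,3R)-2-[4-(benzyloxy)-3-methoxybenzyl]-3-(3,4-dimethoxybenzyl)-2-hydroxy-4-oxobutanoate, via vicinal diol 13 (not isolated)
Conditions: OsO4 (2 mol %), NaIO4 (4 equiv), 2,6-lutidine (2 equiv), dioxane/H2O (3:1), rt; crude aldehyde used at once
Reagents that add atoms: osmium tetroxide, O=[Os](=O)(=O)=O; sodium periodate, [Na+].[O-]I(=O)(=O)=O (oxygen source that regenerates the osmium oxidant)
Why: Lemieux–Johnson oxidation: syn-dihydroxylation of the only alkene and periodate cleavage of diol 13, with 2,6-lutidine holding the medium near neutral so that α-ketol formation and epimerisation α to the aldehyde are suppressed; arenes and the benzyl ether are inert, and the descriptor at C3 changes to R only because the formyl group outranks C2.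

Step 8
Reactants: 14 methyl (2S,3R)-2-[4-(benzyloxy)-3-methoxybenzyl]-3-(3,4-dimethoxybenzyl)-2-hydroxy-4-oxobutanoate
Product: 16 (3S,4S)-3-[4-(benzyloxy)-3-methoxybenzyl]-4-(3,4-dimethoxybenzyl)-3-hydroxydihydrofuran-2(3H)-one, via hydroxy ester 15 (not isolated)
Conditions: NaBH4 (0.5 equiv), THF/MeOH (4:1), −40 °C; then 1 M HCl, rt
Reagents that add atoms: none
Why: Borohydride reduces the aldehyde far faster than the α-hydroxy ester at low temperature, and the γ-hydroxy ester 15 closes to the five-membered lactone by intramolecular transesterification on acidic work-up, helped by the fully substituted α-carbon; neither stereocentre is touched.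

Step 9
Reactants: 16 (3S,4S)-3-[4-(benzyloxy)-3-methoxybenzyl]-4-(3,4-dimethoxybenzyl)-3-hydroxydihydrofuran-2(3H)-one
Product: 17 trachelogenin, (3S,4S)-4-(3,4-dimethoxybenzyl)-3-hydroxy-3-(4-hydroxy-3-methoxybenzyl)dihydrofuran-2(3H)-one
Conditions: H2 (1 atm), 10% Pd/C, EtOAc/EtOH (1:1), rt
Reagents that add atoms: none
Why: Hydrogenolysis of the aryl benzyl ether; the lactone, the methyl ethers and the tertiary alcohol (homobenzylic, not benzylic) are inert.

## Compound list

1 | 4-(benzyloxy)-3-methoxybenzaldehyde (O-benzylvanillin) | COc1cc(C=O)ccc1OCc1ccccc1 | starting material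
2 | methyl acetoacetate | COC(=O)CC(C)=O | starting material
3 | methyl 2-[4-(benzyloxy)-3-methoxybenzylidene]-3-oxobutanoate (E/Z mixture) | COC(=O)C(=Cc1ccc(OCc2ccccc2)c(OC)c1)C(C)=O | intermediate
4 | methyl 2-[4-(benzyloxy)-3-methoxybenzyl]-3-oxobutanoate (racemic) | COC(=O)C(Cc1ccc(OCc2ccccc2)c(OC)c1)C(C)=O | intermediate
5 | methyl 3-[4-(benzyloxy)-3-methoxyphenyl]-2-diazopropanoate | COC(=O)C(=[N+]=[N-])Cc1ccc(OCc2ccccc2)c(OC)c1 | intermediate
6 | (R)-but-3-yn-2-ol | C[C@@H](O)C#C | starting material
7 | 3,4-dimethoxybenzyl bromide | COc1ccc(CBr)cc1OC | starting material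
8 | bromomagnesium (R)-4-(bromomagnesio)but-3-yn-2-olate, the dimagnesium alkynide (not isolated) | C[C@@H](O[Mg]Br)C#C[Mg]Br | intermediate
9 | (R)-5-(3,4-dimethoxyphenyl)pent-3-yn-2-ol | C[C@@H](O)C#CCc1ccc(OC)c(OC)c1 | intermediate
10 | (R,E)-5-(3,4-dimethoxyphenyl)pent-3-en-2-ol | C[C@@H](O)/C=C/Cc1ccc(OC)c(OC)c1 | intermediate
11 | oxonium ylide from the carbene carbon of 5 and the hydroxyl oxygen of 10, drawn without the metal (not isolated) | COC(=O)[C-](Cc1ccc(OCc2ccccc2)c(OC)c1)[OH+][C@H](C)/C=C/Cc1ccc(OC)c(OC)c1 | intermediate
12 | methyl (2S,3S,E)-2-[4-(benzyloxy)-3-methoxybenzyl]-3-(3,4-dimethoxybenzyl)-2-hydroxyhex-4-enoate | COc1cc(C[C@@](O)(C(=O)OC)[C@H](/C=C/C)Cc2ccc(OC)c(OC)c2)ccc1OCc1ccccc1 | intermediate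
13 | methyl (2S,3S)-2-[4-(benzyloxy)-3-methoxybenzyl]-3-(3,4-dimethoxybenzyl)-2,4,5-trihydroxyhexanoate, syn-4,5-diol from either alkene face (not isolated) | COc1cc(C[C@@](O)(C(=O)OC)[C@H](C(O)C(C)O)Cc2ccc(OC)c(OC)c2)ccc1OCc1ccccc1 | intermediate
14 | methyl (2S,3R)-2-[4-(benzyloxy)-3-methoxybenzyl]-3-(3,4-dimethoxybenzyl)-2-hydroxy-4-oxobutanoate | COc1cc(C[C@@](O)(C(=O)OC)[C@H](C=O)Cc2ccc(OC)c(OC)c2)ccc1OCc1ccccc1 | intermediate
15 | methyl (2S,3S)-2-[4-(benzyloxy)-3-methoxybenzyl]-3-(3,4-dimethoxybenzyl)-2,4-dihydroxybutanoate (not isolated) | COc1cc(C[C@@](O)(C(=O)OC)[C@H](CO)Cc2ccc(OC)c(OC)c2)ccc1OCc1ccccc1 | intermediate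
16 | (3S,4S)-3-[4-(benzyloxy)-3-methoxybenzyl]-4-(3,4-dimethoxybenzyl)-3-hydroxydihydrofuran-2(3H)-one | COc1cc(C[C@@]2(O)C(=O)OC[C@@H]2Cc2ccc(OC)c(OC)c2)ccc1OCc1ccccc1 | intermediate
17 | trachelogenin, (3S,4S)-4-(3,4-dimethoxybenzyl)-3-hydroxy-3-(4-hydroxy-3-methoxybenzyl)dihydrofuran-2(3H)-one | COc1cc(C[C@@]2(O)C(=O)OC[C@@H]2Cc2ccc(OC)c(OC)c2)ccc1O | target

## Step count and risk

Total: 9 steps. Longest linear sequence: 7 steps (1, 2, 3, 6, 7, 8, 9); the alcohol branch (4, 5) joins at step 6.

**Step 6 (key step, proposed extension).**
- What may go wrong: 1,2-hydride shift in the carbenoid to the cinnamate; proton transfer within the ylide outrunning the [2,3]-shift (plain O–H insertion); loss of facial control at the ylide carbon if the metal departs before the C–C bond forms, giving a mixture at C2.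
- Fallback (known chemistry): set out from 5 and 10 and run the O–H insertion deliberately (Cu(OTf)2 cat., CH2Cl2, a known reaction of α-alkyl diazoesters with alcohols). This gives the α-allyloxy ester methyl 3-[4-(benzyloxy)-3-methoxyphenyl]-2-{[(2R,3E)-5-(3,4-dimethoxyphenyl)pent-3-en-2-yl]oxy}propanoate F1 as both C2 epimers, which converge on enolisation. Its lithium enolate (LDA, THF, −78 → −20 °C) would undergo the ester-enolate [2,3]-Wittig rearrangement through the same five-membered envelope and return the route at 12. C3 would again come from chirality transfer and C2 from the enolate geometry; any C2 epimer would be removed by chromatography. Any O–H insertion product from the main experiment could be fed into the same step.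

**Step 4.**
- What may go wrong: Wurtz-type homocoupling or solvolysis of the labile electron-rich benzylic bromide; O-alkylation of the alkoxide; base-induced isomerisation of the 1-aryl-2-alkyne to an allene.
- Fallback: set out from 6 and silylate (TBSCl, imidazole) to (R)-tert-butyl(but-3-yn-2-yloxy)dimethylsilane F2. Zirconium-catalysed hydroboration with pinacolborane (Cp2Zr(H)Cl cat.) gives (R,E)-tert-butyldimethyl{[4-(4,4,5,5-tetramethyl-1,3,2-dioxaborolan-2-yl)but-3-en-2-yl]oxy}silane F3. Suzuki–Miyaura coupling of F3 with 7 (PdCl2(dppf), K2CO3, THF/H2O) gives (R,E)-tert-butyl{[5-(3,4-dimethoxyphenyl)pent-3-en-2-yl]oxy}dimethylsilane F4, and TBAF returns the route at 10. Step 5 is then not needed.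

**Step 7.**
- What may go wrong: lactonisation of the intermediate diol onto the ester before periodate cleaves it; epimerisation α to the aldehyde or retro-aldol cleavage during the aqueous reaction.
- Fallback: set out from 12 and ozonise in CH2Cl2/MeOH at −78 °C, stopping at the first excess of ozone to spare the arenes, then add NaBH4 to the cold solution. This reduces the peroxidic intermediate directly to hydroxy ester 15, which lactonises on acidic work-up, so the route is rejoined at 16 without handling free aldehyde 14.

**Step 2.**
- What may go wrong: sluggish hydride transfer to the electron-rich arylidene; retro-Knoevenagel or Michael addition of a second acetoacetate on prolonged heating.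
- Fallback: set out from 1 and reduce with NaBH4 to [4-(benzyloxy)-3-methoxyphenyl]methanol F5. SOCl2 converts it to 1-(benzyloxy)-4-(chloromethyl)-2-methoxybenzene F6, and C-alkylation of excess 2 (K2CO3, acetone, reflux) returns the route at 4, replacing steps 1 and 2.

## Further compounds

F1 | step 6 | methyl 3-[4-(benzyloxy)-3-methoxyphenyl]-2-{[(2R,3E)-5-(3,4-dimethoxyphenyl)pent-3-en-2-yl]oxy}propanoate (both C2 epimers) | COC(=O)C(Cc1ccc(OCc2ccccc2)c(OC)c1)O[C@H](C)/C=C/Cc1ccc(OC)c(OC)c1
F2 | step 4 | (R)-tert-butyl(but-3-yn-2-yloxy)dimethylsilane | C[C@@H](O[Si](C)(C)C(C)(C)C)C#C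
F3 | step 4 | (R,E)-tert-butyldimethyl{[4-(4,4,5,5-tetramethyl-1,3,2-dioxaborolan-2-yl)but-3-en-2-yl]oxy}silane | C[C@@H](O[Si](C)(C)C(C)(C)C)/C=C/B1OC(C)(C)C(C)(C)O1
F4 | step 4 | (R,E)-tert-butyl{[5-(3,4-dimethoxyphenyl)pent-3-en-2-yl]oxy}dimethylsilane | C[C@@H](O[Si](C)(C)C(C)(C)C)/C=C/Cc1ccc(OC)c(OC)c1
F0 | step 7 | none | none
F5 | step 2 | [4-(benzyloxy)-3-methoxyphenyl]methanol | COc1cc(CO)ccc1OCc1ccccc1
F6 | step 2 | 1-(benzyloxy)-4-(chloromethyl)-2-methoxybenzene | COc1cc(CCl)ccc1OCc1ccccc1
A1 | alternative 1 | 3-(benzyloxy)-3-[4-(benzyloxy)-3-methoxybenzyl]-4-[2-(3,4-dimethoxyphenyl)-1,3-dithian-2-yl]-5-(l-menthyloxy)dihydrofuran-2(3H)-one (C3 benzyl trans to the C4 group, C4 group trans to the C5 menthyloxy group) | O=C1O[C@@H](O[C@@H]4C[C@H](C)CC[C@H]4C(C)C)[C@H](C2(c3ccc(OC)c(OC)c3)SCCCS2)[C@@]1(OCc1ccccc1)Cc1ccc(OCc2ccccc2)c(OC)c1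
A2 | alternative 1 | (5R)-3-(benzyloxy)-5-(l-menthyloxy)furan-2(5H)-one | O=C1O[C@@H](O[C@@H]2C[C@H](C)CC[C@H]2C(C)C)C=C1OCc1ccccc1
A3 | alternative 1 | 2-(3,4-dimethoxyphenyl)-1,3-dithiane | COc1ccc(C2SCCCS2)cc1OC
A4 | alternative 1 | 4-(benzyloxy)-3-methoxybenzyl bromide | COc1cc(CBr)ccc1OCc1ccccc1
A5 | alternative 2 | (S)-2-[1-(benzyloxy)-3-(3,4-dimethoxyphenyl)propan-2-yl]-4,4,5,5-tetramethyl-1,3,2-dioxaborolane | c1ccccc1COC[C@@H](B2OC(C)(C)C(C)(C)O2)Cc2ccc(OC)c(OC)c2
A6 | alternative 2 | 4,4,5,5-tetramethyl-2-vinyl-1,3,2-dioxaborolane | C=CB1OC(C)(C)C(C)(C)O1
A7 | alternative 2 | (benzyloxymethyl)lithium | [Li]COCc1ccccc1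
A8 | alternative 2 | 3,4-dimethoxyphenyl trifluoromethanesulfonate | COc1ccc(OS(=O)(=O)C(F)(F)F)cc1OC
A9 | alternative 3 | (3S,4S)-3-[4-(benzyloxy)-3-methoxybenzyl]-3-{[4-(benzyloxy)-3-methoxybenzyl]oxy}-4-(3,4-dimethoxybenzyl)dihydrofuran-2(3H)-one | COc1cc(C[C@@]2(OCc3ccc(OCc4ccccc4)c(OC)c3)C(=O)OC[C@@H]2Cc2ccc(OC)c(OC)c2)ccc1OCc1ccccc1
A10 | alternative 3 | (R)-3-diazo-4-(3,4-dimethoxybenzyl)dihydrofuran-2(3H)-one | [N-]=[N+]=C1C(=O)OC[C@@H]1Cc1ccc(OC)c(OC)c1
A11 | alternative 3 | bis[4-(benzyloxy)-3-methoxybenzyl] ether | COc1cc(COCc2ccc(OCc3ccccc3)c(OC)c2)ccc1OCc1ccccc1
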